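**Retrosynthetic overview**

1. Numbering used here (ad hoc): cyclohexane C1 (carries the exocyclic methylene carbon C17)–C2–C3–C4 (O)–C5 (quaternary, CH3 = C18)–C6; cyclopentane C5–C6–C9–C8–C7; bridge C9–C10 (CH3)–C11 (O)–C12–C13=C14 (CH3)–C15 (O)–C16–C2.
2. End game: tripropanoate 28 ⇐ triol 27 ⇐ allylic tetraol 24 (reductive 1,3-transposition sets C6–H and the exocyclic methylene) ⇐ keto lactone 23 (LiAlH4).
3. Key disconnection: C1–C2 and C4–C5 of 23 are opened together to macrolactone 21. The enabling feature is that C17 and the oxygen on C15 can close a six-membered lactone C17–C1–C2–C16–C15–O across the C1–C2 bond, C5 is the γ-carbon of the C17 ester dienolate (through C1 and C6), and C4 is 1,3 to C2, so a C17(=O)–O–C15 ester tether with a C2=C3–C4(=O)OPh enoate on C16 turns both bonds into six-membered closures.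
4. 21 ⇐ cross-metathesis ⇐ macrolactonisation (O–C17) ⇐ linear seco acid 18 (two Keck allylations for C11 and C15, Stork–Zhao/formylation for 13Z, copper hydride hydroboration for C10, CO for C17) ⇐ cyclopentene 4 from (R)-limonene (C9 from the chiral pool).
5. Ring order: cyclopentene (step 2) → 11-membered macrolactone (step 15) → in one operation the 11-membered carbocycle and the cyclohexane, with a temporary δ-lactone (step 17) → lactone opened (step 18).

Key step: step 17

Remark: the ligand antipodes written for steps 6, 8 and 13 are those expected from the usual facial preferences of these catalysts; if a sense proved opposite, the other antipode would be used.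

**Route**

Step 1
Reactants: 1 (R)-(+)-limonene
Product: 3 (3R)-6-oxo-3-(prop-1-en-2-yl)heptanal, via ozonide 2 (not isolated)
Conditions: O3 (1.0 equiv), CH2Cl2, −78 °C; then PPh3, −78 °C to rt
Reagents that add atoms: ozone [O-][O+]=O
Why: Ozonolysis with reductive work-up is faster at the electron-rich trisubstituted ring alkene than at the 1,1-disubstituted isopropenyl group, so one equivalent of ozone should cleave only the ring and leave the stereocentre untouched.

Step 2
Reactants: 3 (3R)-6-oxo-3-(prop-1-en-2-yl)heptanal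
Product: 4 (5S)-2-methyl-5-(prop-1-en-2-yl)cyclopent-1-ene-1-carbaldehyde
Conditions: piperidine (cat.), AcOH (cat.), toluene, 80 °C
Reagents that add atoms: none
Why: Intramolecular aldol condensation, in which the aldehyde enamine attacks the methyl ketone in a five-membered closure and dehydration gives the tetrasubstituted enal; the stereocentre (future C9) sits on a carbon that is not enolisable in the product.

Step 3
Reactants: 4 (5S)-2-methyl-5-(prop-1-en-2-yl)cyclopent-1-ene-1-carbaldehyde
Product: 5 [(5S)-2-methyl-5-(prop-1-en-2-yl)cyclopent-1-en-1-yl]methanol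
Conditions: NaBH4, CeCl3·7H2O, MeOH, 0 °C
Reagents that add atoms: none
Why: Luche reduction delivers hydride 1,2 to the conjugated aldehyde and leaves both alkenes alone; no stereocentre is formed.

Step 4
Reactants: 5 [(5S)-2-methyl-5-(prop-1-en-2-yl)cyclopent-1-en-1-yl]methanol
Product: 6 methyl [(5S)-2-methyl-5-(prop-1-en-2-yl)cyclopent-1-en-1-yl]methyl carbonate
Conditions: ClCO2Me, pyridine, CH2Cl2, 0 °C
Reagents that add atoms: methyl chloroformate COC(=O)Cl
Why: Acylation of the primary allylic alcohol gives the carbonate that serves as the ionisable group for the carbonylation.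

Step 5
Reactants: 6 methyl [(5S)-2-methyl-5-(prop-1-en-2-yl)cyclopent-1-en-1-yl]methyl carbonate
Product: 7 methyl 2-[(5S)-2-methyl-5-(prop-1-en-2-yl)cyclopent-1-en-1-yl]acetate
Conditions: Pd(OAc)2 (5 mol %), PPh3, CO (20 bar), THF, 50 °C
Reagents that add atoms: carbon monoxide [C-]#[O+]
Why: Decarboxylative carbonylation of an allylic carbonate: zerovalent palladium ionises the carbonate, CO inserts at the unhindered primary terminus of the π-allyl complex and the released methoxide captures the acylpalladium, so the tetrasubstituted C5=C6 alkene stays in place and the future C17 is installed.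

Step 6
Reactants: 7 methyl 2-[(5S)-2-methyl-5-(prop-1-en-2-yl)cyclopent-1-en-1-yl]acetate
Product: 9 methyl 2-{(5S)-5-[(2S)-1-hydroxypropan-2-yl]-2-methylcyclopent-1-en-1-yl}acetate, via pinacol boronate 8 (not isolated)
Conditions: CuCl (5 mol %), (R)-DTBM-SEGPHOS, KOtBu (10 mol %), HBpin, THF, rt; then NaBO3·4H2O, THF/H2O
Reagents that add atoms: pinacolborane CC1(C)OBOC1(C)C (boron in 8 only); sodium perborate [Na+].[O-]OB=O
Why: Copper hydride catalysed anti-Markovnikov hydroboration of the 1,1-disubstituted alkene, in which the chiral bisphosphine–copper hydride selects the alkene face and so sets C10 by catalyst control, followed by stereoretentive C–B oxidation; the tetrasubstituted alkene and the ester should not react.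

Step 7
Reactants: 9 methyl 2-{(5S)-5-[(2S)-1-hydroxypropan-2-yl]-2-methylcyclopent-1-en-1-yl}acetate
Product: 10 methyl 2-{(5S)-2-methyl-5-[(2S)-1-oxopropan-2-yl]cyclopent-1-en-1-yl}acetate
Conditions: Dess–Martin periodinane, NaHCO3, CH2Cl2, 0 °C
Reagents that add atoms: none
Why: Dess–Martin oxidation under buffered, non-basic conditions should give the α-branched aldehyde without epimerising C10.

Step 8
Reactants: 10 methyl 2-{(5S)-2-methyl-5-[(2S)-1-oxopropan-2-yl]cyclopent-1-en-1-yl}acetate
Product: 11 methyl 2-{(5S)-5-[(2S,3S)-3-hydroxyhex-5-en-2-yl]-2-methylcyclopent-1-en-1-yl}acetate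
Conditions: Ti(OiPr)4 (10 mol %), (S)-BINOL (20 mol %), 4 Å MS, allylSnBu3, CH2Cl2, −20 °C
Reagents that add atoms: allyltributylstannane C=CC[Sn](CCCC)(CCCC)CCCC
Why: Keck asymmetric allylation, in which the BINOL–titanium Lewis acid exposes one aldehyde face so that C11 is set by catalyst control, in the same 10,11-syn sense as the Felkin preference of the α-methyl aldehyde.

Step 9
Reactants: 11 methyl 2-{(5S)-5-[(2S,3S)-3-hydroxyhex-5-en-2-yl]-2-methylcyclopent-1-en-1-yl}acetate
Product: 12 methyl 2-{(5S)-2-methyl-5-[(2S,3S)-3-(pivaloyloxy)hex-5-en-2-yl]cyclopent-1-en-1-yl}acetate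
Conditions: PivCl, pyridine, DMAP (cat.), CH2Cl2, rt
Reagents that add atoms: pivaloyl chloride CC(C)(C)C(Cl)=O
Why: Acylation; the pivalate has no α-hydrogen (inert to the base of step 17), blocks the competing seven-membered lactonisation in step 15 and is removed by LiAlH4 in step 18.

Step 10
Reactants: 12 methyl 2-{(5S)-2-methyl-5-[(2S,3S)-3-(pivaloyloxy)hex-5-en-2-yl]cyclopent-1-en-1-yl}acetate
Product: 14 methyl 2-{(5S)-2-methyl-5-[(2S,3S)-5-oxo-3-(pivaloyloxy)pentan-2-yl]cyclopent-1-en-1-yl}acetate, via diol 13 (not isolated)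
Conditions: OsO4 (2 mol %), NaIO4, 2,6-lutidine, dioxane/H2O, rt
Reagents that add atoms: osmium tetroxide O=[Os](=O)(=O)=O; sodium periodate [Na+].[O-]I(=O)(=O)=O
Why: Lemieux–Johnson oxidation, in which osmylation is faster at the monosubstituted terminal alkene than at the hindered tetrasubstituted ring alkene and periodate cleaves the diol to the aldehyde (C13).

Step 11
Reactants: 14 methyl 2-{(5S)-2-methyl-5-[(2S,3S)-5-oxo-3-(pivaloyloxy)pentan-2-yl]cyclopent-1-en-1-yl}acetate
Product: 15 methyl 2-{(5S)-5-[(2S,3S,5Z)-6-iodo-3-(pivaloyloxy)hept-5-en-2-yl]-2-methylcyclopent-1-en-1-yl}acetate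
Conditions: EtPPh3I, n-BuLi, THF; I2, −78 °C; NaN(SiMe3)2, −20 °C; then 14, −78 °C
Reagents that add atoms: ethyltriphenylphosphonium iodide CC[P+](c1ccccc1)(c1ccccc1)c1ccccc1.[I-]; iodine II
Why: Stork–Zhao olefination, in which the α-iodo ylide should give the (Z)-iodoalkene (iodine cis to the C12 chain) under kinetic control at low temperature, fixing the 13Z geometry before the base can eliminate the β-pivaloyloxy group.

Step 12
Reactants: 15 methyl 2-{(5S)-5-[(2S,3S,5Z)-6-iodo-3-(pivaloyloxy)hept-5-en-2-yl]-2-methylcyclopent-1-en-1-yl}acetate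
Product: 16 methyl 2-{(5S)-2-methyl-5-[(2S,3S,5Z)-6-methyl-7-oxo-3-(pivaloyloxy)hept-5-en-2-yl]cyclopent-1-en-1-yl}acetate
Conditions: Pd(PPh3)4 (5 mol %), CO (3 bar), Bu3SnH (slow addition), THF, 50 °C
Reagents that add atoms: carbon monoxide [C-]#[O+]
Why: Palladium-catalysed reductive carbonylation (formylation) of the alkenyl iodide, in which oxidative addition, CO insertion and hydride transfer from the stannane occur with retention of alkene geometry and both esters are tolerated.

Step 13
Reactants: 16 methyl 2-{(5S)-2-methyl-5-[(2S,3S,5Z)-6-methyl-7-oxo-3-(pivaloyloxy)hept-5-en-2-yl]cyclopent-1-en-1-yl}acetate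
Product: 17 methyl 2-{(5S)-5-[(2S,3S,5Z,7R)-7-hydroxy-6-methyl-3-(pivaloyloxy)deca-5,9-dien-2-yl]-2-methylcyclopent-1-en-1-yl}acetate
Conditions: Ti(OiPr)4 (10 mol %), (R)-BINOL (20 mol %), 4 Å MS, allylSnBu3, CH2Cl2, −20 °C
Reagents that add atoms: allyltributylstannane C=CC[Sn](CCCC)(CCCC)CCCC
Why: Keck asymmetric allylation of the enal by 1,2-addition, with the antipodal BINOL–titanium catalyst setting C15 by catalyst control since no nearby stereocentre competes.

Step 14
Reactants: 17 methyl 2-{(5S)-5-[(2S,3S,5Z,7R)-7-hydroxy-6-methyl-3-(pivaloyloxy)deca-5,9-dien-2-yl]-2-methylcyclopent-1-en-1-yl}acetate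
Product: 18 2-{(5S)-5-[(2S,3S,5Z,7R)-7-hydroxy-6-methyl-3-(pivaloyloxy)deca-5,9-dien-2-yl]-2-methylcyclopent-1-en-1-yl}acetic acid
Conditions: LiOH, THF/MeOH/H2O, 0 °C to rt; then aq. HCl to pH 4
Reagents that add atoms: lithium hydroxide [Li+].[OH-]
Why: Saponification of the unhindered methyl ester should be much faster than that of the hindered pivalate.

Step 15
Reactants: 18 2-{(5S)-5-[(2S,3S,5Z,7R)-7-hydroxy-6-methyl-3-(pivaloyloxy)deca-5,9-dien-2-yl]-2-methylcyclopent-1-en-1-yl}acetic acid
Product: 20 15-allyl macrolactone (11-membered lactone C17(=O)–O–C15 of 18; 9S,10S,11S,13Z,15R; C5=C6; 11-O-pivaloyl), via mixed anhydride 19 (not isolated)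
Conditions: 2-methyl-6-nitrobenzoic anhydride, DMAP, NEt3, toluene (1 mM, syringe pump), rt
Reagents that add atoms: 2-methyl-6-nitrobenzoic anhydride Cc1cccc([N+](=O)[O-])c1C(=O)OC(=O)c1c(C)cccc1[N+](=O)[O-] (acyl group in 19 only)
Why: Shiina macrolactonisation, in which the mixed anhydride is transferred by DMAP to the C15 hydroxyl under high dilution; the cis C13=C14 alkene and the ring-fused C6–C9 unit should preorganise the chain for 11-membered closure, with retention at C15.

Step 16
Reactants: 20 15-allyl macrolactone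
Product: 21 phenyl enoate macrolactone (as 20, with (E)-CH2–CH=CH–C(=O)OPh on C15, i.e. C16, C2=C3, C4)
Conditions: phenyl acrylate (5 equiv), second-generation Hoveyda–Grubbs catalyst RuCl2(=CH-C6H4-2-OiPr)(H2IMes) (5 mol %), CH2Cl2, 40 °C
Reagents that add atoms: phenyl acrylate C=CC(=O)Oc1ccccc1
Why: Cross-metathesis between the only monosubstituted alkene and the electron-poor acrylate should give the (E)-enoate, the tri- and tetrasubstituted alkenes being inert to the ruthenium carbene.

Step 17
Reactants: 21 phenyl enoate macrolactone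
Product: 23 tricyclic keto lactone (2R,5S,9S,10S,11S,13Z,15R; 4-oxo; C1=C6; C17(=O)–O–C15 lactone; 11-O-pivaloyl), via Michael adduct 22 (not isolated)
Conditions: LiN(SiMe3)2 (1.1 equiv), THF (5 mM), −78 °C to −20 °C; aq. NH4Cl
Reagents that add atoms: none
Why: Proposed new method: LiN(SiMe3)2 should remove the doubly activated C1–H (α to the lactone carbonyl C17 and allylic to C5=C6), and the ester enolate then adds through C1 to C2 of the tethered phenyl enoate in a 6-exo-trig Michael closure of the ring C1–C17(=O)–O–C15–C16–C2, which at the same time closes the 11-membered carbocycle across the macrolactone; the closest known reaction type is the intramolecular ester-enolate Michael addition followed by Claisen acylation (Michael–Dieckmann annulation). Proton transfer from the now tertiary C1–H, mediated by HN(SiMe3)2, should convert the phenyl ester enolate into the more stable lactone dienolate O–C17=C1–C6=C5, whose α-carbon cannot reach the acyl group, so its γ-carbon C5 attacks the phenyl ester carbonyl C4 in a 6-(enolendo)-exo-trig acylation that closes the cyclohexane, expels phenoxide and returns conjugation (C1=C6) to the lactone. C2 is set in the Michael stage by C15: the C1–C6 and C15–C14 bonds are the two ends of the existing bridge and must lie on one face of the new lactone ring, so the enoate should react with C3 on the opposite, open face (C3 trans to C14). C5 is then set by C2 and the ring system: the lactone holds C16 pseudo-equatorial on the forming cyclohexene, the C3–C4 arm can therefore reach only the face of C5=C6 that is syn to the C9–C10 bond, and the C18 methyl (cis to C1 on the alkene) becomes axial on the other face. The step needs α-deprotonation at C1 rather than γ-deprotonation of the enoate (kinetic acidity of the allylic lactone CH2 at −78 °C), 1,4- rather than 1,2-addition (six- against eight-membered closure) and C- rather than O-acylation (O-acylation is reversed by phenoxide, C–C formation is not).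

Step 18
Reactants: 23 tricyclic keto lactone
Product: 24 tetraol (2R,4S,5S,9S,10S,11S,13Z,15R; 4,11,15,17-tetrahydroxy; C1=C6)
Conditions: LiAlH4, THF, 0 °C to rt; Rochelle salt work-up
Reagents that add atoms: none
Why: Hydride reduction, in which the lactone is opened by 1,2-reduction to the primary allylic alcohol at C17 and the C15 alcohol, the pivalate is cleaved, and the C4 ketone is attacked along the axial trajectory on the face opposite to the axial C18 methyl, which should give the equatorial (4S) alcohol.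

Step 19
Reactants: 24 tetraol
Product: 27 triol (2R,4S,5S,6S,9R,10S,11S,13Z,15R; 4,11,15-trihydroxy; exocyclic C1=C17), via sulfonylhydrazine 25 (not isolated), via allylic diazene 26 (not isolated)
Conditions: 2-nitrobenzenesulfonylhydrazide, PPh3, DEAD, N-methylmorpholine, −30 °C, then rt
Reagents that add atoms: 2-nitrobenzenesulfonylhydrazide NNS(=O)(=O)c1ccccc1[N+](=O)[O-] (nitrogen in 25 and 26 only)
Why: Mitsunobu displacement of the primary allylic alcohol by the acidic sulfonylhydrazide (faster than reaction of the three secondary alcohols), loss of sulfinate and retro-ene loss of dinitrogen (allylic diazene rearrangement) should move the alkene to the exocyclic position and deliver hydrogen to C6 from the face not covered by the C10–C16 bridge, the face of the C18 methyl, which sets the cis ring fusion.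

Step 20
Reactants: 27 triol
Product: 28 target tripropanoate (CNP0315827.1)
Conditions: (EtCO)2O, DMAP, NEt3, CH2Cl2, rt to 40 °C
Reagents that add atoms: propanoic anhydride CCC(=O)OC(=O)CC
Why: Exhaustive DMAP-catalysed acylation of the three secondary alcohols, with no stereocentre affected.

**Compound list**

1 | (R)-(+)-limonene | CC1=CC[C@@H](CC1)C(C)=C | starting material
2 | ozonide of the ring alkene of 1 (1,2,4-trioxolane) | CC12CC[C@H](CC(O1)OO2)C(C)=C | intermediate
3 | (3R)-6-oxo-3-(prop-1-en-2-yl)heptanal | O=CC[C@@H](CCC(C)=O)C(C)=C | intermediate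
4 | (5S)-2-methyl-5-(prop-1-en-2-yl)cyclopent-1-ene-1-carbaldehyde | O=CC1=C(C)CC[C@H]1C(C)=C | intermediate
5 | [(5S)-2-methyl-5-(prop-1-en-2-yl)cyclopent-1-en-1-yl]methanol | OCC1=C(C)CC[C@H]1C(C)=C | intermediate
6 | methyl [(5S)-2-methyl-5-(prop-1-en-2-yl)cyclopent-1-en-1-yl]methyl carbonate | COC(=O)OCC1=C(C)CC[C@H]1C(C)=C | intermediate
7 | methyl 2-[(5S)-2-methyl-5-(prop-1-en-2-yl)cyclopent-1-en-1-yl]acetate | COC(=O)CC1=C(C)CC[C@H]1C(C)=C | intermediate
8 | pinacol boronate of 9 (Bpin in place of OH) | COC(=O)CC1=C(C)CC[C@H]1[C@H](C)CB1OC(C)(C)C(C)(C)O1 | intermediate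
9 | methyl 2-{(5S)-5-[(2S)-1-hydroxypropan-2-yl]-2-methylcyclopent-1-en-1-yl}acetate | COC(=O)CC1=C(C)CC[C@H]1[C@H](C)CO | intermediate
10 | methyl 2-{(5S)-2-methyl-5-[(2S)-1-oxopropan-2-yl]cyclopent-1-en-1-yl}acetate | COC(=O)CC1=C(C)CC[C@H]1[C@H](C)C=O | intermediate
11 | methyl 2-{(5S)-5-[(2S,3S)-3-hydroxyhex-5-en-2-yl]-2-methylcyclopent-1-en-1-yl}acetate | COC(=O)CC1=C(C)CC[C@H]1[C@H](C)[C@@H](O)CC=C | intermediate
12 | methyl 2-{(5S)-2-methyl-5-[(2S,3S)-3-(pivaloyloxy)hex-5-en-2-yl]cyclopent-1-en-1-yl}acetate | COC(=O)CC1=C(C)CC[C@H]1[C@H](C)[C@@H](OC(=O)C(C)(C)C)CC=C | intermediate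
13 | methyl 2-{(5S)-5-[(2S,3S)-5,6-dihydroxy-3-(pivaloyloxy)hexan-2-yl]-2-methylcyclopent-1-en-1-yl}acetate (both C5 epimers) | COC(=O)CC1=C(C)CC[C@H]1[C@H](C)[C@@H](OC(=O)C(C)(C)C)CC(O)CO | intermediate
14 | methyl 2-{(5S)-2-methyl-5-[(2S,3S)-5-oxo-3-(pivaloyloxy)pentan-2-yl]cyclopent-1-en-1-yl}acetate | COC(=O)CC1=C(C)CC[C@H]1[C@H](C)[C@@H](OC(=O)C(C)(C)C)CC=O | intermediate
15 | methyl 2-{(5S)-5-[(2S,3S,5Z)-6-iodo-3-(pivaloyloxy)hept-5-en-2-yl]-2-methylcyclopent-1-en-1-yl}acetate | COC(=O)CC1=C(C)CC[C@H]1[C@H](C)[C@@H](OC(=O)C(C)(C)C)C/C=C(/C)I | intermediate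
16 | methyl 2-{(5S)-2-methyl-5-[(2S,3S,5Z)-6-methyl-7-oxo-3-(pivaloyloxy)hept-5-en-2-yl]cyclopent-1-en-1-yl}acetate | COC(=O)CC1=C(C)CC[C@H]1[C@H](C)[C@@H](OC(=O)C(C)(C)C)C/C=C(/C)C=O | intermediate
17 | methyl 2-{(5S)-5-[(2S,3S,5Z,7R)-7-hydroxy-6-methyl-3-(pivaloyloxy)deca-5,9-dien-2-yl]-2-methylcyclopent-1-en-1-yl}acetate | COC(=O)CC1=C(C)CC[C@H]1[C@H](C)[C@@H](OC(=O)C(C)(C)C)C/C=C(/C)[C@H](O)CC=C | intermediate
18 | 2-{(5S)-5-[(2S,3S,5Z,7R)-7-hydroxy-6-methyl-3-(pivaloyloxy)deca-5,9-dien-2-yl]-2-methylcyclopent-1-en-1-yl}acetic acid | OC(=O)CC1=C(C)CC[C@H]1[C@H](C)[C@@H](OC(=O)C(C)(C)C)C/C=C(/C)[C@H](O)CC=C | intermediate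
19 | mixed anhydride of 18 with 2-methyl-6-nitrobenzoic acid | Cc1cccc([N+](=O)[O-])c1C(=O)OC(=O)CC1=C(C)CC[C@H]1[C@H](C)[C@@H](OC(=O)C(C)(C)C)C/C=C(/C)[C@H](O)CC=C | intermediate
20 | 15-allyl macrolactone: 11-membered lactone C17(=O)–O–C15 of 18 (9S,10S,11S,13Z,15R; C5=C6; 11-O-pivaloyl) | O=C1CC2=C(C)CC[C@H]2[C@H](C)[C@@H](OC(=O)C(C)(C)C)C/C=C(/C)[C@@H](CC=C)O1 | intermediate
21 | phenyl enoate macrolactone: as 20 with (E)-CH2CH=CHC(=O)OPh on C15 | O=C1CC2=C(C)CC[C@H]2[C@H](C)[C@@H](OC(=O)C(C)(C)C)C/C=C(/C)[C@@H](C/C=C/C(=O)Oc2ccccc2)O1 | intermediate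
22 | Michael adduct: C1–C2 bonded, δ-lactone C17(=O)–O–C15–C16–C2–C1, CH2C(=O)OPh on C2 (2R,15R; C1 not defined) | O=C(C[C@H]1C[C@H]2OC(=O)C1C1=C(C)CC[C@H]1[C@H](C)[C@@H](OC(=O)C(C)(C)C)C/C=C2/C)Oc1ccccc1 | intermediate
23 | tricyclic keto lactone (2R,5S,9S,10S,11S,13Z,15R; 4-oxo; C1=C6; C17(=O)–O–C15; 11-O-pivaloyl) | O=C4C=1[C@H]2CC(=O)[C@@]3(C)CC[C@@H]([C@H](C)[C@@H](OC(=O)C(C)(C)C)C/C=C(/C)[C@H](O4)C2)C=13 | intermediate
24 | tetraol (2R,4S,5S,9S,10S,11S,13Z,15R; 4,11,15,17-tetrahydroxy; C1=C6) | OCC=1[C@H]2C[C@H](O)[C@@]3(C)CC[C@@H]([C@H](C)[C@@H](O)C/C=C(/C)[C@H](O)C2)C=13 | intermediate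
25 | N-(C17-alkyl)-N-(2-nitrobenzenesulfonyl)hydrazine of 24 | NN(CC=1[C@H]2C[C@H](O)[C@@]3(C)CC[C@@H]([C@H](C)[C@@H](O)C/C=C(/C)[C@H](O)C2)C=13)S(=O)(=O)c1ccccc1[N+](=O)[O-] | intermediate
26 | C17 monoalkyl diazene of 24 | N=NCC=1[C@H]2C[C@H](O)[C@@]3(C)CC[C@@H]([C@H](C)[C@@H](O)C/C=C(/C)[C@H](O)C2)C=13 | intermediate
27 | triol (2R,4S,5S,6S,9R,10S,11S,13Z,15R; 4,11,15-trihydroxy; exocyclic C1=C17) | C=C1[C@H]2C[C@H](O)[C@@]3(C)CC[C@@H]([C@H](C)[C@@H](O)C/C=C(/C)[C@H](O)C2)[C@@H]13 | intermediate
28 | target tripropanoate (CNP0315827.1) | C=C1[C@H]2C[C@H](OC(=O)CC)[C@@]3(C)CC[C@@H]([C@H](C)[C@@H](OC(=O)CC)C/C=C(/C)[C@H](OC(=O)CC)C2)[C@@H]13 | target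

**Totals and risks**

Total step count: 20. Longest linear sequence: 20 steps (from (R)-limonene).

Most likely to fail, in this order:

1. Step 17 (proposed new method). The process at risk is the second stage: the proton shuttle to the lactone dienolate may be slow, and O-acylation or ketene loss from the phenyl ester enolate may then outrun the γ-acylation, so that only the Michael ring closes. The fallback takes the two bond formations apart with known chemistry, setting out from 20 and returning at 24. Cross-metathesis of 20 with S-ethyl thioacrylate (second-generation Hoveyda–Grubbs catalyst) would give the thioenoate macrolactone F1. LiN(SiMe3)2 at −78 °C with a cold acetic acid quench would stop at the intramolecular ester-enolate Michael adduct, thioester F2. Fukuyama reduction (Et3SiH, Pd/C) would give the aldehyde F3. Me2AlCl-promoted carbonyl-ene (Prins) closure of the aldehyde onto the tetrasubstituted C5=C6 alkene, with loss of the acidic C1–H, would give the hydroxy lactone F4, which already carries the C4 hydroxyl. LiAlH4 would then give 24.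

2. Step 15. The process at risk is oligomerisation in competition with closure of the 11-membered ring, together with isomerisation of the β,γ-unsaturated acyl donor while it is activated. The fallback activates the alcohol instead of the acid, setting out from 16 and returning at 20. Keck allylation of 16 with (S)-BINOL would give the C15 epimer F5, and LiOH would give the epimeric seco acid F6. Mitsunobu macrolactonisation (PPh3, DIAD, toluene, high dilution) would then close the ring by carboxylate displacement with inversion at C15 and give 20.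

3. Step 19. The processes at risk are poor facial selectivity of the hydrogen transfer to C6 (the diazene can in principle swing to either face) and etherification of the activated primary alcohol by the C15 hydroxyl. The fallback replaces the sigmatropic transfer by a metal-delivered hydride, setting out from 24 and returning at 27. Selective methoxycarbonylation of the primary allylic hydroxyl (ClCO2Me, pyridine, −30 °C) would give the carbonate F7. Palladium-catalysed formate hydrogenolysis (Pd(OAc)2, PBu3, HCO2H, NEt3, THF) would deliver hydride from palladium to the more substituted allyl terminus C6, the metal being bound on the face away from the bridge, and give 27.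

Further compounds
F1 | step 17 | thioenoate macrolactone (as 21 with C(=O)SEt in place of C(=O)OPh) | O=C1CC2=C(C)CC[C@H]2[C@H](C)[C@@H](OC(=O)C(C)(C)C)C/C=C(/C)[C@@H](C/C=C/C(=O)SCC)O1
F2 | step 17 | Michael adduct thioester (as 22 with S-ethyl thioester) | CCSC(=O)C[C@H]1C[C@H]2OC(=O)C1C1=C(C)CC[C@H]1[C@H](C)[C@@H](OC(=O)C(C)(C)C)C/C=C2/C
F3 | step 17 | Michael adduct aldehyde (C4 as CHO) | O=CC[C@H]1C[C@H]2OC(=O)C1C1=C(C)CC[C@H]1[C@H](C)[C@@H](OC(=O)C(C)(C)C)C/C=C2/C
F4 | step 17 | tricyclic hydroxy lactone (as 23 with (4S)-hydroxyl in place of the ketone) | O=C4C=1[C@H]2C[C@H](O)[C@@]3(C)CC[C@@H]([C@H](C)[C@@H](OC(=O)C(C)(C)C)C/C=C(/C)[C@H](O4)C2)C=13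
F5 | step 15 | C15 epimer of 17 (7S in the side chain) | COC(=O)CC1=C(C)CC[C@H]1[C@H](C)[C@@H](OC(=O)C(C)(C)C)C/C=C(/C)[C@@H](O)CC=C
F6 | step 15 | C15 epimer of seco acid 18 | OC(=O)CC1=C(C)CC[C@H]1[C@H](C)[C@@H](OC(=O)C(C)(C)C)C/C=C(/C)[C@@H](O)CC=C
F7 | step 19 | C17 methyl carbonate of tetraol 24 | COC(=O)OCC=1[C@H]2C[C@H](O)[C@@]3(C)CC[C@@H]([C@H](C)[C@@H](O)C/C=C(/C)[C@H](O)C2)C=13
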